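(Readings and results are simulated for an exercise.)

The easy step first: ash and oak both read flat. Oak, with 0.47 M of reagent at 25 °C, holds a mean of 58.7 % target from 0.500 h on, and ash is flat from 3.00 h even at 10 °C.

common to all: substrate 0.11 M; free catalyst 55 µM
- ash: reagent 0.059 M; temperature 10 °C; run made earlier
- oak: reagent 0.47 M; temperature 25 °C; run made earlier
- Monday's: reagent 0.110 M; temperature 25 °C; time 15 h
- Sunday's: reagent 0.0800 M; temperature 25 °C; time 15 h
- Saturday's: reagent 0.300 M; temperature 25 °C; time 15 h
- Thursday's: reagent 0.0400 M; temperature 25 °C; time 15 h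
- Friday's: reagent 0.0600 M; temperature 25 °C; time 15 h

| ash: time / h | ash: target / % | oak: time / h | oak: target / % |
|---|---|---|---|
| 3.00 | 17.1 | 0.500 | 61.5 |
| 5.00 | 16.7 | 1.33 | 57.3 |
| 8.00 | 18.2 | 2.50 | 59.1 |
| 10.0 | 17.8 | 4.00 | 57.5 |
| 12.0 | 16.5 | 6.00 | 60.0 |
| 15.0 | 16.0 | 8.00 | 56.6 |

(standard deviation of a reading: 1 percentage point)

1. ranking by amount of target, in percent of the substrate charged, from high to low, at 15 h (Monday's / Sunday's / Saturday's / Thursday's / Friday's)
2. the amount of target, in percent of the substrate charged of the flask you put first, at 15 h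
3. the amount of target, in percent of the substrate charged of the flask you put last, at 15 h

You take over the flasks. I expect their target to stand still before you read them, because oak's flat stretch starts early against 15 h. So leave them closed at temperature and don't add reagent.

I carry one number, the crossing charge R×: oak's plateau times the substrate charged, 0.0645 M. I assume one reagent per target, and that less reagent gives no more target at 25 °C. Below R× the charge is the tighter ceiling: Thursday's, with 0.0400 M of reagent, the limiting reagent, stays under 36.4 %. Above R× oak's plateau is the ceiling: Saturday's, with 0.300 M, stays under 58.7 %.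

The forecast says “I read the plateaus as equilibrium”. It gives Saturday's > Monday's > Sunday's > Friday's > Thursday's, with 46.5 % first and 9.4 % last. Those are estimates and mine are ceilings, and both of its figures lie under mine.

The flasks give Saturday's > Monday's > Sunday's > Friday's > Thursday's, with 55.7 % first and 18.2 % last.

    substrate + reagent ⇌ target (K = 34.0 M⁻¹, k = 0.00450 M⁻¹ s⁻¹, Ea = 57.0 kJ mol⁻¹, ΔH = 19.0 kJ mol⁻¹)
    substrate + reagent ⇌ isomer of the product (K = 22.0 M⁻¹, k = 2.40 × 10⁻⁴ M⁻¹ s⁻¹, Ea = 77.0 kJ mol⁻¹, ΔH = −32.0 kJ mol⁻¹)
    target + free catalyst ⇌ isomer of the product + free catalyst, rate k3*[free catalyst]*[target] forward; the back reaction follows from the equilibrium constant (k = 14.0 M⁻¹ s⁻¹, Ea = 53.0 kJ mol⁻¹)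
    substrate + free catalyst → spent catalyst (k = 0.00370 M⁻¹ s⁻¹, Ea = 58.0 kJ mol⁻¹)
    (constants at 25 °C)

Both ceilings hold: Saturday's stands under 58.7 %, and Thursday's reaches half of its 36.4 %. In Thursday's at 15.0 h, the step to target alone, both ways together, relaxes with a half-life of 0.374 h, far shorter than 15 h. Its target reads 18.4 % at 7.50 h and 18.2 % at 15.0 h, the picture of thermodynamic control.

A neighbour flask is Thursday's with 0.16 M of reagent. It lies above R×, so its ceiling is oak's 58.7 %. It gives 48.6 % target.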